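**Retrosynthetic overview**

1. Feature the route rests on: in the cyclohexane ring the quaternary carbon C1 (CMe2) lies between the two halogen-bearing carbons C2 (Br) and C6 (Cl), so neither halide can be put in by substitution on the ring. C6–C1 is therefore taken from the α-carbon and the gem-dimethyl carbon of pantolactone, and C2, a former internal vinyl carbon, receives bromine by atom transfer.
2. Endgame disconnections: C8–Br and C4–Cl by two allylic substitutions (C4 with inversion of a carbinol from a reagent-controlled reduction); the C5=C7 alkene by SNi′ transposition of a C5 vinyl carbinol, its geometry fixed by a temporary C4 ketone.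
3. Ring formation: the single ring closes once, in a 6-endo bromine-transfer radical cyclisation of an acyclic bromomethyl ketone that forms C3–C4 and C2–Br.
4. The cyclisation precursor comes from (S)-pantolactone by triflate/chloride inversion, Weinreb ring opening, oxidation, methylenation and bromomethyl homologation.

Key step: step 7

Assumption: positions are given in target numbering (ring C1 = CMe2, C2 = CHBr, C3 = CH2, C4 = CHCl, C5 = alkene carbon, C6 = CHCl next to C1; side chain C7, C8); (S)-(+)-pantolactone is taken as a commercial chiral-pool material; the C4 and C5 centres made in steps 9 and 10 are left uncontrolled because steps 11 and 12 erase them.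

**Route**

Step 1
Reactants: 1 (S)-(+)-pantolactone; 2 trifluoromethanesulfonic anhydride
Product: 3 (S)-4,4-dimethyl-2-oxooxolan-3-yl trifluoromethanesulfonate
Conditions: Tf2O, pyridine, CH2Cl2, −20 → 0 °C
Reagents that add atoms: trifluoromethanesulfonic anhydride, O=S(=O)(OS(=O)(=O)C(F)(F)F)C(F)(F)F
Why: O-sulfonylation of the secondary α-hydroxy lactone leaves the C–O bond untouched, so the (S) configuration is kept and the hydroxyl becomes a leaving group reactive enough for substitution next to the quaternary carbon.

Step 2
Reactants: 3 (S)-4,4-dimethyl-2-oxooxolan-3-yl trifluoromethanesulfonate; 4 tetrabutylammonium chloride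
Product: 5 (R)-3-chloro-4,4-dimethyloxolan-2-one
Conditions: n-Bu4NCl (1.1 equiv), CH2Cl2, −20 → 0 °C
Reagents that add atoms: tetrabutylammonium chloride, CCCC[N+](CCCC)(CCCC)CCCC.[Cl-]
Why: SN2 displacement of an α-carbonyl triflate by chloride should proceed with clean inversion to the (R)-chloride, the carbonyl accelerating substitution and the ring tying back the gem-dimethyl group, while the small excess of chloride at low temperature keeps degenerate chloride exchange from eroding the configuration.

Step 3
Reactants: 5 (R)-3-chloro-4,4-dimethyloxolan-2-one; 6 N,O-dimethylhydroxylamine hydrochloride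
Product: 7 (2R)-2-chloro-4-hydroxy-N-methoxy-N,3,3-trimethylbutanamide
Conditions: MeNH(OMe)·HCl, AlMe3, CH2Cl2, 0 → 20 °C; aq potassium sodium tartrate work-up; used crude at once
Reagents that add atoms: N,O-dimethylhydroxylamine hydrochloride, CNOC.Cl
Why: Weinreb aminolysis of a lactone with the dimethylaluminium amide, which is nucleophilic but too weakly basic to enolise the α-chloro centre, should open the ring, and the hydroxy amide is carried on directly because it can relactonise on standing.

Step 4
Reactants: 7 (2R)-2-chloro-4-hydroxy-N-methoxy-N,3,3-trimethylbutanamide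
Product: 8 (2R)-2-chloro-N-methoxy-N,3,3-trimethyl-4-oxobutanamide
Conditions: Dess–Martin periodinane, NaHCO3, CH2Cl2, 0 → 20 °C
Reagents that add atoms: none
Why: Dess–Martin oxidation of the primary neopentyl alcohol under buffered, non-basic conditions should give an aldehyde that has no α-hydrogen and therefore cannot enolise or eliminate, while the α-chloro amide is untouched.

Step 5
Reactants: 8 (2R)-2-chloro-N-methoxy-N,3,3-trimethyl-4-oxobutanamide; 9 methyltriphenylphosphonium bromide
Product: 10 (2R)-2-chloro-N-methoxy-N,3,3-trimethylpent-4-enamide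
Conditions: Ph3PCH3Br, KN(SiMe3)2, THF, −78 → 0 °C (ylide added to the aldehyde)
Reagents that add atoms: methyltriphenylphosphonium bromide, C[P+](c1ccccc1)(c1ccccc1)c1ccccc1.[Br-]
Why: Wittig methylenation of a non-enolisable aldehyde is fast at low temperature, whereas the ylide is too weak a base to deprotonate the α-chloro amide and too slow to attack the Weinreb carbonyl, so the C6 configuration should be kept.

Step 6
Reactants: 10 (2R)-2-chloro-N-methoxy-N,3,3-trimethylpent-4-enamide; 11 dibromomethane
Product: 12 (3R)-1-bromo-3-chloro-4,4-dimethylhex-5-en-2-one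
Conditions: CH2Br2, MeLi·LiBr (added slowly), THF/Et2O, −78 °C; then sat. aq NH4Cl at −78 °C
Reagents that add atoms: dibromomethane, BrCBr
Why: Carbenoid homologation of a Weinreb amide with bromomethyllithium made in situ by lithium–bromine exchange should stop at the chelated tetrahedral adduct, which collapses on work-up to the bromomethyl ketone without any enolate chemistry at C6.

Step 7
Reactants: 12 (3R)-1-bromo-3-chloro-4,4-dimethylhex-5-en-2-one
Product: 13 (2R,4S)-4-bromo-2-chloro-3,3-dimethylcyclohexan-1-one
Conditions: CuBr (10 mol%), tris(2-pyridylmethyl)amine (10 mol%), degassed 1,2-dichloroethane (0.02 M), 60 °C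
Reagents that add atoms: none
Why: Monovalent copper bromide carrying tris(2-pyridylmethyl)amine abstracts bromine from the primary α-bromo ketone, the electrophilic α-keto radical at C4 adds to the terminal vinyl carbon C3, and the secondary radical left at C2 takes bromine back from the divalent copper bromide complex, so C3–C4 and C2–Br are formed with the substrate's own bromine and the catalyst is regenerated; this is a copper-catalysed atom-transfer radical cyclisation, and the closest known reactions are halogen-atom-transfer cyclisations of 2-oxohex-5-enyl radicals generated from α-halo ketones. The cyclohexanone ring closes in the 6-endo-trig mode, because a radical whose carbonyl carbon lies within the nascent ring reaches the alkene terminus more easily than the inner carbon and because the inner carbon C2 is screened by the adjoining quaternary C1. The new stereocentre C2 is set by the C6 chlorine: in the cyclised radical that chlorine should sit axial (anti to one methyl group, dipole opposed to the carbonyl), which closes the axial approach to C2 on its own side, so bromine is delivered equatorially and ends trans to chlorine, giving (2R,4S)-13. The step needs selective activation of C–Br in the presence of the α-chloro ketone, which the weaker C–Br bond and a low catalyst loading should secure, and it needs cyclisation to outpace reduction or hydrogen abstraction of the α-keto radical, which the gem-dimethyl group and the unhindered alkene terminus favour. The secondary bromide produced is unactivated and should not be re-opened by the catalyst.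

Step 8
Reactants: 13 (2R,4S)-4-bromo-2-chloro-3,3-dimethylcyclohexan-1-one; 14 triethylsilyl trifluoromethanesulfonate
Product: 15 {[(4S,6R)-4-bromo-6-chloro-5,5-dimethylcyclohex-1-en-1-yl]oxy}triethylsilane
Conditions: Et3SiOTf, Et3N, CH2Cl2, −20 → 0 °C
Reagents that add atoms: triethylsilyl trifluoromethanesulfonate, CC[Si](CC)(CC)OS(=O)(=O)C(F)(F)F
Why: Soft enolisation should give the silyl enol ether towards C4, because the C6 hydrogen is equatorial and buried next to the quaternary carbon, and since no free enolate is formed neither Favorskii rearrangement nor 1,3-elimination onto the C2 bromide can start.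

Step 9
Reactants: 15 {[(4S,6R)-4-bromo-6-chloro-5,5-dimethylcyclohex-1-en-1-yl]oxy}triethylsilane; 16 3-chloroperoxybenzoic acid
Product: 17 (2R,4S)-4-bromo-2-chloro-3,3-dimethyl-6-[(triethylsilyl)oxy]cyclohexan-1-one
Conditions: mCPBA, NaHCO3, CH2Cl2, −20 → 0 °C
Reagents that add atoms: 3-chloroperoxybenzoic acid, OOC(=O)c1cccc(Cl)c1
Why: Rubottom oxidation (epoxidation of the electron-rich enol ether, ring opening and 1,4-silyl shift) should give the α-silyloxy ketone with oxygen on C4, the configuration of this new centre being immaterial because step 11 oxidises it away.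

Step 10
Reactants: 17 (2R,4S)-4-bromo-2-chloro-3,3-dimethyl-6-[(triethylsilyl)oxy]cyclohexan-1-one; 18 vinylmagnesium bromide
Product: 20 (4S,6R)-4-bromo-6-chloro-1-ethenyl-5,5-dimethylcyclohexane-1,2-diol, via triethylsilyl ether 19 (not isolated)
Conditions: CH2=CHMgBr, CeCl3, THF, −78 °C; then 1 M HCl, THF/MeOH, −78 → 20 °C
Reagents that add atoms: vinylmagnesium bromide, C=C[Mg]Br
Why: 1,2-Addition of the weakly basic vinylcerium reagent to the hindered, enolisable ketone should give the tertiary alkoxide, which is protonated cold before it can displace the neighbouring C6 chloride, and the dilute acid then removes the triethylsilyl group, the C5 centre being uncontrolled because it becomes sp2 in step 12.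

Step 11
Reactants: 20 (4S,6R)-4-bromo-6-chloro-1-ethenyl-5,5-dimethylcyclohexane-1,2-diol
Product: 21 (3R,5S)-5-bromo-3-chloro-2-ethenyl-2-hydroxy-4,4-dimethylcyclohexan-1-one
Conditions: Dess–Martin periodinane, NaHCO3, CH2Cl2, 0 °C
Reagents that add atoms: none
Why: Dess–Martin oxidation should take the secondary hydroxyl of the secondary/tertiary diol to the C4 ketone without touching the tertiary allylic alcohol, and it is run without amine base because the product is a β-bromo ketone that could lose HBr.

Step 12
Reactants: 21 (3R,5S)-5-bromo-3-chloro-2-ethenyl-2-hydroxy-4,4-dimethylcyclohexan-1-one; 22 thionyl chloride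
Product: 23 (2Z,3S,5S)-5-bromo-3-chloro-2-(2-chloroethylidene)-4,4-dimethylcyclohexan-1-one
Conditions: SOCl2, pyridine (10 mol%), Et2O, 0 → 20 °C
Reagents that add atoms: thionyl chloride, ClS(Cl)=O
Why: Chlorosulfite formation and SNi′ collapse, the allylic transposition known for α-hydroxy-α-vinyl carbonyl compounds, should move the leaving oxygen on C5 to a chloride on C8 under the drive of conjugation with the C4 carbonyl, and C8 should settle anti to that carbonyl and hence cis to C6, which is the target (Z) geometry.

Step 13
Reactants: 23 (2Z,3S,5S)-5-bromo-3-chloro-2-(2-chloroethylidene)-4,4-dimethylcyclohexan-1-one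
Product: 24 (1R,2Z,3S,5S)-5-bromo-3-chloro-2-(2-chloroethylidene)-4,4-dimethylcyclohexan-1-ol
Conditions: (S)-1-methyl-3,3-diphenyltetrahydro-1H,3H-pyrrolo[1,2-c][1,3,2]oxazaborole ((S)-Me-CBS, 0.3 equiv), BH3·SMe2, THF, −30 °C; then MeOH, aq NH4Cl
Reagents that add atoms: none
Why: Corey–Bakshi–Shibata reduction under reagent control, with the alkylidene carbon C5 as the large and C3H2 as the small flank, should deliver hydride to the face syn to the C6 chlorine and give the (R)-carbinol with OH trans to that chlorine by clean 1,2-reduction that leaves the halides alone.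

Step 14
Reactants: 24 (1R,2Z,3S,5S)-5-bromo-3-chloro-2-(2-chloroethylidene)-4,4-dimethylcyclohexan-1-ol; 25 caesium acetate
Product: 26 (2Z)-2-[(2S,4S,6R)-4-bromo-2-chloro-6-hydroxy-3,3-dimethylcyclohexylidene]ethyl acetate
Conditions: CsOAc, DMF, 25 °C
Reagents that add atoms: caesium acetate, [Cs+].CC(=O)[O-]
Why: SN2 displacement of the primary allylic chloride by acetate is far faster than any reaction at the neopentyl C6 chloride or C2 bromide, and it replaces the C8 halide by an oxygen that cannot exchange with chloride in the next step.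

Step 15
Reactants: 26 (2Z)-2-[(2S,4S,6R)-4-bromo-2-chloro-6-hydroxy-3,3-dimethylcyclohexylidene]ethyl acetate; 27 hexachloroacetone
Product: 28 (2Z)-2-[(2S,4S,6S)-4-bromo-2,6-dichloro-3,3-dimethylcyclohexylidene]ethyl acetate
Conditions: Ph3P, hexachloroacetone, CH2Cl2, −20 → 0 °C
Reagents that add atoms: hexachloroacetone, O=C(C(Cl)(Cl)Cl)C(Cl)(Cl)Cl
Why: Appel-type chlorination with Ph3P and hexachloroacetone is known to convert secondary allylic alcohols into chlorides by direct SN2 with inversion and little allylic shift, and here chloride should displace the oxyphosphonium group from the half-chair in which that group is pseudoaxial, giving the (S)-chloride cis to the C6 chlorine.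

Step 16
Reactants: 28 (2Z)-2-[(2S,4S,6S)-4-bromo-2,6-dichloro-3,3-dimethylcyclohexylidene]ethyl acetate
Product: 29 (2Z)-2-[(2S,4S,6S)-4-bromo-2,6-dichloro-3,3-dimethylcyclohexylidene]ethan-1-ol
Conditions: i-Bu2AlH, CH2Cl2, −78 °C; aq potassium sodium tartrate work-up
Reagents that add atoms: none
Why: Reductive cleavage of the acetate with i-Bu2AlH at −78 °C is chosen over basic methanolysis so that the two allylic chlorides and the bromide meet neither a nucleophile nor a base.

Step 17
Reactants: 29 (2Z)-2-[(2S,4S,6S)-4-bromo-2,6-dichloro-3,3-dimethylcyclohexylidene]ethan-1-ol; 30 tetrabromomethane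
Product: 31 (1S,3S,5S,4Z)-1-bromo-4-(2-bromoethylidene)-3,5-dichloro-2,2-dimethylcyclohexane
Conditions: CBr4, Ph3P, CH2Cl2, −20 → 0 °C
Reagents that add atoms: tetrabromomethane, BrC(Br)(Br)Br
Why: Appel bromination of the primary allylic alcohol is a fast SN2 reaction at unhindered C8 at low temperature, so the secondary allylic chlorides and the alkene geometry should not be disturbed.

**Compound list**

1 | (S)-(+)-pantolactone | CC1(C)COC(=O)[C@H]1O | starting material
2 | trifluoromethanesulfonic anhydride | O=S(=O)(OS(=O)(=O)C(F)(F)F)C(F)(F)F | starting material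
3 | (S)-4,4-dimethyl-2-oxooxolan-3-yl trifluoromethanesulfonate | CC1(C)COC(=O)[C@H]1OS(=O)(=O)C(F)(F)F | intermediate
4 | tetrabutylammonium chloride | CCCC[N+](CCCC)(CCCC)CCCC.[Cl-] | starting material
5 | (R)-3-chloro-4,4-dimethyloxolan-2-one | CC1(C)COC(=O)[C@@H]1Cl | intermediate
6 | N,O-dimethylhydroxylamine hydrochloride | CNOC.Cl | starting material
7 | (2R)-2-chloro-4-hydroxy-N-methoxy-N,3,3-trimethylbutanamide | CON(C)C(=O)[C@H](Cl)C(C)(C)CO | intermediate
8 | (2R)-2-chloro-N-methoxy-N,3,3-trimethyl-4-oxobutanamide | CON(C)C(=O)[C@H](Cl)C(C)(C)C=O | intermediate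
9 | methyltriphenylphosphonium bromide | C[P+](c1ccccc1)(c1ccccc1)c1ccccc1.[Br-] | starting material
10 | (2R)-2-chloro-N-methoxy-N,3,3-trimethylpent-4-enamide | CON(C)C(=O)[C@H](Cl)C(C)(C)C=C | intermediate
11 | dibromomethane | BrCBr | starting material
12 | (3R)-1-bromo-3-chloro-4,4-dimethylhex-5-en-2-one | C=CC(C)(C)[C@@H](Cl)C(=O)CBr | intermediate
13 | (2R,4S)-4-bromo-2-chloro-3,3-dimethylcyclohexan-1-one | CC1(C)[C@@H](Br)CCC(=O)[C@@H]1Cl | intermediate
14 | triethylsilyl trifluoromethanesulfonate | CC[Si](CC)(CC)OS(=O)(=O)C(F)(F)F | starting material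
15 | {[(4S,6R)-4-bromo-6-chloro-5,5-dimethylcyclohex-1-en-1-yl]oxy}triethylsilane | CC[Si](CC)(CC)OC1=CC[C@H](Br)C(C)(C)[C@H]1Cl | intermediate
16 | 3-chloroperoxybenzoic acid | OOC(=O)c1cccc(Cl)c1 | starting material
17 | (2R,4S)-4-bromo-2-chloro-3,3-dimethyl-6-[(triethylsilyl)oxy]cyclohexan-1-one, configuration at the silyloxy carbon (target C4) not defined | CC[Si](CC)(CC)OC1C[C@H](Br)C(C)(C)[C@@H](Cl)C1=O | intermediate
18 | vinylmagnesium bromide | C=C[Mg]Br | starting material
19 | (2R,4S)-4-bromo-2-chloro-1-ethenyl-3,3-dimethyl-6-[(triethylsilyl)oxy]cyclohexan-1-ol, configuration at the two oxygen-bearing carbons not defined | C=CC1(O)C(O[Si](CC)(CC)CC)C[C@H](Br)C(C)(C)[C@H]1Cl | intermediate (not isolated)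
20 | (4S,6R)-4-bromo-6-chloro-1-ethenyl-5,5-dimethylcyclohexane-1,2-diol, configuration at C1 and C2 not defined | C=CC1(O)C(O)C[C@H](Br)C(C)(C)[C@H]1Cl | intermediate
21 | (3R,5S)-5-bromo-3-chloro-2-ethenyl-2-hydroxy-4,4-dimethylcyclohexan-1-one, configuration at C2 not defined | C=CC1(O)C(=O)C[C@H](Br)C(C)(C)[C@H]1Cl | intermediate
22 | thionyl chloride | ClS(Cl)=O | starting material
23 | (2Z,3S,5S)-5-bromo-3-chloro-2-(2-chloroethylidene)-4,4-dimethylcyclohexan-1-one | CC1(C)[C@@H](Br)CC(=O)/C(=C/CCl)[C@@H]1Cl | intermediate
24 | (1R,2Z,3S,5S)-5-bromo-3-chloro-2-(2-chloroethylidene)-4,4-dimethylcyclohexan-1-ol | CC1(C)[C@@H](Br)C[C@@H](O)/C(=C/CCl)[C@@H]1Cl | intermediate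
25 | caesium acetate | [Cs+].CC(=O)[O-] | starting material
26 | (2Z)-2-[(2S,4S,6R)-4-bromo-2-chloro-6-hydroxy-3,3-dimethylcyclohexylidene]ethyl acetate | CC1(C)[C@@H](Br)C[C@@H](O)/C(=C/COC(C)=O)[C@@H]1Cl | intermediate
27 | hexachloroacetone | O=C(C(Cl)(Cl)Cl)C(Cl)(Cl)Cl | starting material
28 | (2Z)-2-[(2S,4S,6S)-4-bromo-2,6-dichloro-3,3-dimethylcyclohexylidene]ethyl acetate | CC1(C)[C@@H](Br)C[C@H](Cl)/C(=C/COC(C)=O)[C@@H]1Cl | intermediate
29 | (2Z)-2-[(2S,4S,6S)-4-bromo-2,6-dichloro-3,3-dimethylcyclohexylidene]ethan-1-ol | CC1(C)[C@@H](Br)C[C@H](Cl)/C(=C/CO)[C@@H]1Cl | intermediate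
30 | tetrabromomethane | BrC(Br)(Br)Br | starting material
31 | (1S,3S,5S,4Z)-1-bromo-4-(2-bromoethylidene)-3,5-dichloro-2,2-dimethylcyclohexane (CNP0156384.1) | CC1(C)[C@@H](Br)C[C@H](Cl)/C(=C/CBr)[C@@H]1Cl | target

**Step count and risks**

Total step count: 17. Longest linear sequence: 17 steps (the route is fully linear from 1).

Steps most likely to fail:

Step 7. Three processes may spoil it. The α-keto radical may be reduced by monovalent copper to an enolate before it cyclises, with loss of bromine. Activation of the primary C–Br bond may be slow enough for the C6 chlorine to be abstracted too, giving epimerisation and halogen scrambling. Bromine may be transferred to both faces of C2. The fallback sets out from 10 and returns at 13, and adds an activating ester. Acylation of the lithium enolate of tert-butyl acetate (LiN(i-Pr)2, THF, −78 °C) with Weinreb amide 10 would give tert-butyl (4R)-4-chloro-5,5-dimethyl-3-oxohept-6-enoate F1. N-Bromosuccinimide with catalytic Mg(ClO4)2 would brominate the active methylene to tert-butyl (4R)-2-bromo-4-chloro-5,5-dimethyl-3-oxohept-6-enoate F2. This doubly activated bromide is the standard substrate class for copper-catalysed atom-transfer cyclisation and should close at room temperature (CuBr, 2,2′-bipyridine), too mild to touch C6–Cl, to tert-butyl (3R,5S)-5-bromo-3-chloro-4,4-dimethyl-2-oxocyclohexane-1-carboxylate F3. CF3CO2H would cleave the ester to (3R,5S)-5-bromo-3-chloro-4,4-dimethyl-2-oxocyclohexane-1-carboxylic acid F4, which loses CO2 on warming in toluene to give 13, with no base used at any point.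

Step 13. The catalyst may fail to override the ring's own preference, so that hydride enters anti to the axial C6 chlorine and the C4 epimer forms. The fallback sets out from 23 and returns at 24, and accepts that bias. Reduction with NaBH4 and CeCl3 in MeOH at −78 °C would give (1S,2Z,3S,5S)-5-bromo-3-chloro-2-(2-chloroethylidene)-4,4-dimethylcyclohexan-1-ol F5. Mitsunobu inversion with chloroacetic acid (Ph3P, diisopropyl azodicarboxylate, THF), in which the carboxylate enters on the open face anti to the C6 chlorine, would give (1R,2Z,3S,5S)-5-bromo-3-chloro-2-(2-chloroethylidene)-4,4-dimethylcyclohexyl chloroacetate F6. Brief methanolysis (K2CO3, MeOH, −10 °C) would release 24.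

Step 12. The chlorosulfite may collapse without allylic shift or eliminate towards C6, the acid set free may trigger an α-ketol shift, or the alkene may form as a mixture of geometrical isomers. The fallback sets out from 21 and returns at 26, and transposes oxygen to oxygen instead. Acid-catalysed acetylation of the tertiary alcohol (Ac2O, Sc(OTf)3, MeCN, −20 °C) would give (2R,4S)-4-bromo-2-chloro-1-ethenyl-3,3-dimethyl-6-oxocyclohexyl acetate F7. The reversible [3,3] shift of allylic acetates catalysed by divalent palladium (PdCl2(MeCN)2, THF, 20 °C) would lead to the conjugated, thermodynamically preferred (2Z)-2-[(2S,4S)-4-bromo-2-chloro-3,3-dimethyl-6-oxocyclohexylidene]ethyl acetate F8. The reduction of step 13 applied to F8 would give 26 directly, so that 23, 24 and step 14 are bypassed.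

Further compounds
F1 | step 7 | tert-butyl (4R)-4-chloro-5,5-dimethyl-3-oxohept-6-enoate | C=CC(C)(C)[C@@H](Cl)C(=O)CC(=O)OC(C)(C)C
F2 | step 7 | tert-butyl (4R)-2-bromo-4-chloro-5,5-dimethyl-3-oxohept-6-enoate | C=CC(C)(C)[C@@H](Cl)C(=O)C(Br)C(=O)OC(C)(C)C
F3 | step 7 | tert-butyl (3R,5S)-5-bromo-3-chloro-4,4-dimethyl-2-oxocyclohexane-1-carboxylate | CC(C)(C)OC(=O)C1C[C@H](Br)C(C)(C)[C@@H](Cl)C1=O
F4 | step 7 | (3R,5S)-5-bromo-3-chloro-4,4-dimethyl-2-oxocyclohexane-1-carboxylic acid | OC(=O)C1C[C@H](Br)C(C)(C)[C@@H](Cl)C1=O
F5 | step 13 | (1S,2Z,3S,5S)-5-bromo-3-chloro-2-(2-chloroethylidene)-4,4-dimethylcyclohexan-1-ol | CC1(C)[C@@H](Br)C[C@H](O)/C(=C/CCl)[C@@H]1Cl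
F6 | step 13 | (1R,2Z,3S,5S)-5-bromo-3-chloro-2-(2-chloroethylidene)-4,4-dimethylcyclohexyl chloroacetate | CC1(C)[C@@H](Br)C[C@@H](OC(=O)CCl)/C(=C/CCl)[C@@H]1Cl
F7 | step 12 | (2R,4S)-4-bromo-2-chloro-1-ethenyl-3,3-dimethyl-6-oxocyclohexyl acetate | C=CC1(OC(C)=O)C(=O)C[C@H](Br)C(C)(C)[C@H]1Cl
F8 | step 12 | (2Z)-2-[(2S,4S)-4-bromo-2-chloro-3,3-dimethyl-6-oxocyclohexylidene]ethyl acetate | CC1(C)[C@@H](Br)CC(=O)/C(=C/COC(C)=O)[C@@H]1Cl
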